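## Retrosynthetic overview

- **Feature** (tetralin numbering: C1 = ArCH, C2/C3 = CH2OH-bearing carbons, C4 = CH2). C1 is a diarylmethine CH. It is bonded to C8a of ring A, para to the C6 OH, and to C1′ of ring C, para to the C4′ OH. Both C–aryl bonds are therefore Friedel–Crafts bonds to one carbon at the aldehyde oxidation level.
- 16 ⇒ all-trans diester 15 (two ester reductions; C2/C3 equilibrated against C1) ⇒ 14 ⇒ formylsuccinate 10 + guaiacol 11 (cut C1–C1′ and C1–C8a).
- 10 ⇒ (R)-benzylsuccinate 6 + methyl formate 7 (C1–C2) ⇒ Stobbe half-ester 4 (C3 by asymmetric hydrogenation) ⇒ O-benzylisovanillin 2 + dimethyl succinate 3 (C3–C4).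
- Ring order: rings A and C are bought with 1 and 11. Ring B is the only ring made, in step 7.

Key step: step 7

Assumption: (S,S)-Et-DuPHOS is taken to give the R acid 5, by analogy with the face it selects on (Z)-α-acetamidocinnamates (same geometry, CH2CO2H in place of NHAc); the configuration of 5 is to be checked at that stage and the antipodal ligand used if the sense is opposite.

## Route

Step 1
Reactants: 1 isovanillin
Product: 2 3-(benzyloxy)-4-methoxybenzaldehyde
Conditions: BnBr (1.1 equiv), K2CO3 (1.5 equiv), DMF, 25 °C
Reagents that add atoms: benzyl bromide, BrCc1ccccc1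
Why: Williamson ether synthesis on the only acidic OH, giving a benzyl ether that masks the phenol through the two strongly basic steps (2 and 5) and leaves later by neutral hydrogenolysis.

Step 2
Reactants: 2 3-(benzyloxy)-4-methoxybenzaldehyde; 3 dimethyl succinate
Product: 4 (3E)-4-[3-(benzyloxy)-4-methoxyphenyl]-3-(methoxycarbonyl)but-3-enoic acid
Conditions: NaOMe (1.5 equiv), MeOH, reflux; then 1 M HCl; crystallisation
Reagents that add atoms: none
Why: Stobbe condensation, which stops at mono-condensation because the product is a carboxylate, places the free acid on the CH2 arm and favours the E alkene (aryl trans to CO2Me), with NaOMe/MeOH chosen so that ester exchange is degenerate.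

Step 3
Reactants: 4 (3E)-4-[3-(benzyloxy)-4-methoxyphenyl]-3-(methoxycarbonyl)but-3-enoic acid
Product: 5 (3R)-4-[3-(benzyloxy)-4-methoxyphenyl]-3-(methoxycarbonyl)butanoic acid
Conditions: [Rh(cod)2]BF4 (1 mol %), (S,S)-Et-DuPHOS (1.1 mol %), NaOMe (10 mol %), H2 (5 bar), MeOH, 25 °C
Reagents that add atoms: none
Why: Rhodium-catalysed asymmetric hydrogenation of an itaconate-type half-ester, run on the free acid because its carboxyl group and the alkene chelate the cationic rhodium bisphosphine complex as an enamide does, so that H2 is delivered to one alkene face and sets C3 as R while the aryl benzyl ether is untouched by the homogeneous catalyst.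

Step 4
Reactants: 5 (3R)-4-[3-(benzyloxy)-4-methoxyphenyl]-3-(methoxycarbonyl)butanoic acid
Product: 6 dimethyl (2R)-2-[3-(benzyloxy)-4-methoxybenzyl]butanedioate
Conditions: MeOH, H2SO4 (cat.), reflux
Reagents that add atoms: methanol, CO
Why: Fischer esterification, an acidic medium in which the α-stereocentre does not enolise appreciably and the benzyl ether is stable.

Step 5
Reactants: 6 dimethyl (2R)-2-[3-(benzyloxy)-4-methoxybenzyl]butanedioate; 7 methyl formate
Product: 9 dimethyl (3R)-3-[3-(benzyloxy)-4-methoxybenzyl]-2-formylbutanedioate, via lithium enolate 8 (not isolated)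
Conditions: LiN(i-Pr)2 (1.15 equiv), THF, −78 °C, 6 added to the base; HCO2Me (5 equiv), −78 → −30 °C; cold 1 M HCl
Reagents that add atoms: none
Why: Crossed Claisen formylation of a kinetic ester enolate, done while the phenol is still benzylated so that no base is lost to it: the hindered amide should take a proton from the unbranched CH2 (future C2) much faster than the tertiary C3–H beside the benzyl branch, inverse addition at −78 °C keeps deprotonation irreversible, and the product persists as its delocalised enolate, which shields C3–H until the cold acidic quench.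

Step 6
Reactants: 9 dimethyl (3R)-3-[3-(benzyloxy)-4-methoxybenzyl]-2-formylbutanedioate
Product: 10 dimethyl (3R)-2-formyl-3-(3-hydroxy-4-methoxybenzyl)butanedioate
Conditions: H2 (1 atm), 10% Pd/C, EtOAc, 25 °C, stopped after one equivalent of H2; filtration, used directly
Reagents that add atoms: none
Why: Hydrogenolysis of an aryl benzyl ether, which should outrun reduction of the push–pull enol C=C and the chelated formyl group at 1 atm in an aprotic solvent and delivers the sensitive precursor without aqueous work-up.

Step 7
Reactants: 10 dimethyl (3R)-2-formyl-3-(3-hydroxy-4-methoxybenzyl)butanedioate; 11 guaiacol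
Product: 14 dimethyl (1S,3R)-6-hydroxy-1-(4-hydroxy-3-methoxyphenyl)-7-methoxy-1,2,3,4-tetrahydronaphthalene-2,3-dicarboxylate (C2 epimers), via benzylic carbinol 12 (not isolated), via dihydronaphthalene diester 13 (not isolated)
Conditions: 11 (5 equiv), CF3SO3H (20 mol %), (CF3)2CHOH/CH2Cl2 1:4, Ar, 0 °C, 10 added over 2 h; then 40 °C until the isomer distribution is constant; aq. NaHCO3; chromatography
Reagents that add atoms: none
Why: Proposed new method: C-protonation of the enolised formyl ester gives a hydroxycarbenium ion at C1 that ring A attacks through the carbon para to its OH (6-exo-trig Friedel–Crafts hydroxyalkylation, forming C1–C8a and ring B), carbinol 12 ionises to the para-hydroxybenzylic (protonated quinone methide) cation, which rests as its conjugated alkene 13 and is drained by guaiacol attacking through the carbon para to its OH (C1–C1′). The closest known reaction types are the acid cyclodehydration of α-formyl-γ-arylbutyrates to 3,4-dihydro-2-naphthoates, the acid hydroarylation of electron-rich cinnamates by phenols and the intermolecular Friedel–Crafts arylation of 1-tetralol-type cations by phenols, and the new element is running them as one cascade on a chiral succinate. C2 is erased and rewritten through 13, so C3 alone decides C1: adducts from pseudoaxial entry of guaiacol keep the C1–aryl bond parallel to the π system of ring A and should re-ionise on ageing, whereas the isomer with C1 aryl and C3 ester both equatorial (1,3-cis, 1S) holds that bond near the ring A plane, reverts slowest and should accumulate. C2 is set by protonation of 13, is expected to favour the equatorial 2R ester, and is not relied upon because step 8 corrects it. Site selectivity on ring A rests on para activation by the OH (the other ortho carbon of the benzyl unit is squeezed between CH2 and OH), and on guaiacol it rests on OH being the stronger para director and on the bulk of the secondary cation, which disfavours both ortho sites. Adding 10 slowly to excess guaiacol suppresses self-condensation while the intramolecular closure outruns a second guaiacol, so little acyclic bis-guaiacyl adduct should form, and 1,3-trans isomers and guaiacol regioisomers are removed here, before any base is used.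

Step 8
Reactants: 14 dimethyl (1S,3R)-6-hydroxy-1-(4-hydroxy-3-methoxyphenyl)-7-methoxy-1,2,3,4-tetrahydronaphthalene-2,3-dicarboxylate (C2 epimers)
Product: 15 dimethyl (1S,2R,3R)-6-hydroxy-1-(4-hydroxy-3-methoxyphenyl)-7-methoxy-1,2,3,4-tetrahydronaphthalene-2,3-dicarboxylate
Conditions: NaOMe (5 equiv), dry MeOH, Ar, 50 °C; then 1 M HCl, 0 °C; crystallisation
Reagents that add atoms: none
Why: Thermodynamic epimerisation through ester enolates, in which C2–H and C3–H both exchange while the C1 diarylmethine cannot, so the mixture should settle on the isomer with all three ring B substituents equatorial relative to the fixed 1S centre (2R,3R), which is also why 14 has to be free of 1R isomers, since these would converge on the enantiomer.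

Step 9
Reactants: 15 dimethyl (1S,2R,3R)-6-hydroxy-1-(4-hydroxy-3-methoxyphenyl)-7-methoxy-1,2,3,4-tetrahydronaphthalene-2,3-dicarboxylate
Product: 16 (1S,2R,3R)-isolariciresinol (CNP0313668.1)
Conditions: LiAlH4 (6 equiv), THF, 0 → 50 °C; aq. potassium sodium tartrate
Reagents that add atoms: none
Why: LiAlH4 reduction of both methyl esters to primary alcohols, in which the two phenols only consume hydride as aluminium phenoxides and are released on work-up, and no stereocentre drifts because the substrate is already the most stable diastereomer and reduction outruns enolisation.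

## Compound list

1 | isovanillin (3-hydroxy-4-methoxybenzaldehyde) | COc1ccc(C=O)cc1O | starting material
2 | 3-(benzyloxy)-4-methoxybenzaldehyde | COc1ccc(C=O)cc1OCc1ccccc1 | intermediate
3 | dimethyl succinate | COC(=O)CCC(=O)OC | starting material
4 | (3E)-4-[3-(benzyloxy)-4-methoxyphenyl]-3-(methoxycarbonyl)but-3-enoic acid | COC(=O)/C(CC(=O)O)=C/c1ccc(OC)c(OCc2ccccc2)c1 | intermediate
5 | (3R)-4-[3-(benzyloxy)-4-methoxyphenyl]-3-(methoxycarbonyl)butanoic acid | COc1ccc(C[C@@H](C(=O)OC)CC(=O)O)cc1OCc1ccccc1 | intermediate
6 | dimethyl (2R)-2-[3-(benzyloxy)-4-methoxybenzyl]butanedioate | COc1ccc(C[C@@H](C(=O)OC)CC(=O)OC)cc1OCc1ccccc1 | intermediate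
7 | methyl formate | COC=O | starting material
8 | lithium enolate of 6 at the CH2 ester arm (not isolated) | [Li+].COc1ccc(C[C@@H](C(=O)OC)C=C([O-])OC)cc1OCc1ccccc1 | intermediate
9 | dimethyl (3R)-3-[3-(benzyloxy)-4-methoxybenzyl]-2-formylbutanedioate (C2 labile, mainly the 2-hydroxymethylidene enol) | COc1ccc(C[C@@H](C(=O)OC)C(C=O)C(=O)OC)cc1OCc1ccccc1 | intermediate
10 | dimethyl (3R)-2-formyl-3-(3-hydroxy-4-methoxybenzyl)butanedioate (C2 labile, mainly enol) | COc1ccc(C[C@@H](C(=O)OC)C(C=O)C(=O)OC)cc1O | intermediate
11 | guaiacol (2-methoxyphenol) | COc1ccccc1O | starting material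
12 | dimethyl (3R)-1,6-dihydroxy-7-methoxy-1,2,3,4-tetrahydronaphthalene-2,3-dicarboxylate (C1, C2 mixtures; not isolated) | COC(=O)C1C(O)c2cc(OC)c(O)cc2C[C@H]1C(=O)OC | intermediate
13 | dimethyl (2R)-7-hydroxy-6-methoxy-1,2-dihydronaphthalene-2,3-dicarboxylate (not isolated) | COC(=O)C1=Cc2cc(OC)c(O)cc2C[C@H]1C(=O)OC | intermediate
14 | dimethyl (1S,3R)-6-hydroxy-1-(4-hydroxy-3-methoxyphenyl)-7-methoxy-1,2,3,4-tetrahydronaphthalene-2,3-dicarboxylate, C2 epimers | COc1cc([C@H]2c3cc(OC)c(O)cc3C[C@@H](C(=O)OC)C2C(=O)OC)ccc1O | intermediate
15 | dimethyl (1S,2R,3R)-6-hydroxy-1-(4-hydroxy-3-methoxyphenyl)-7-methoxy-1,2,3,4-tetrahydronaphthalene-2,3-dicarboxylate (all-trans) | COc1cc([C@H]2c3cc(OC)c(O)cc3C[C@@H](C(=O)OC)[C@@H]2C(=O)OC)ccc1O | intermediate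
16 | (1S,2R,3R)-isolariciresinol = (6R,7R,8S)-8-(4-hydroxy-3-methoxyphenyl)-6,7-bis(hydroxymethyl)-3-methoxy-5,6,7,8-tetrahydronaphthalen-2-ol | COc1cc([C@H]2c3cc(OC)c(O)cc3C[C@@H](CO)[C@@H]2CO)ccc1O | target

## Step count and risks

Total step count: 9. Longest linear sequence: 9.

**Step 7 (key step).**
- Guaiacol may enter pseudoaxially, anti to the equatorial C3 ester, without re-ionising later. That would fix C1 in the 1,3-trans sense and, after step 8, feed the mirror-image series.
- Guaiacol may attack through the carbon para to OMe or ortho to OH, and this leakage could grow on long ageing.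
- The cascade may stall at the resting alkene. That alkene could then disproportionate, aromatise, or shift its double bond in a way that erases C3.

The fallback uses known chemistry and sets out from 5.
- Selective reduction of the ester of the potassium carboxylate (KOH, then CaCl2/NaBH4, EtOH) and acid lactonisation give (4R)-4-[3-(benzyloxy)-4-methoxybenzyl]oxolan-2-one F1. Its stereocentre is no longer enolisable.
- LiN(i-Pr)2 and commercial 4-(benzyloxy)-3-methoxybenzaldehyde give, trans to the benzyl group, (3S,4R)-3-{[4-(benzyloxy)-3-methoxyphenyl](hydroxy)methyl}-4-[3-(benzyloxy)-4-methoxybenzyl]oxolan-2-one F2.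
- CF3CO2H in CH2Cl2 at 0 °C ionises the carbinol. Ring A closes through a chair-like transition state to the all-trans 6-benzyloxy-1-(4-benzyloxy-3-methoxyphenyl)-7-methoxytetralin 2,3-γ-lactone F3.
- LiAlH4 gives 6,4′-di-O-benzylisolariciresinol F4.
- H2 over Pd/C brings the sequence back to the route at 16.

**Step 5.**
- The tertiary C3–H may be removed in competition, which would erode enantiopurity and allow quaternary formylation.
- Proton exchange between the acidic product and unreacted enolate may limit conversion.

The fallback sets out from 5. It shields C3 as a carboxylate so that only the C2 methylene can be enolised, the tactic of dianion alkylations of 2-substituted succinic acid 4-esters.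
- LiOH in aqueous THF gives (2R)-2-[3-(benzyloxy)-4-methoxybenzyl]butanedioic acid F5.
- Ac2O closes it to (3R)-3-[3-(benzyloxy)-4-methoxybenzyl]oxolane-2,5-dione F6.
- Methanol opens the anhydride at the less hindered carbonyl to (2R)-2-[3-(benzyloxy)-4-methoxybenzyl]-4-methoxy-4-oxobutanoic acid F7.
- LiN(i-Pr)2 (2.2 equiv) followed by 7 gives (2R)-2-[3-(benzyloxy)-4-methoxybenzyl]-3-formyl-4-methoxy-4-oxobutanoic acid F8.
- MeI with KHCO3 in DMF alkylates only the carboxylate and returns to the route at 9.

**Step 6.**
- The enolised formyl group may be over-reduced or hydrogenolysed while the benzyl ether is being cleaved.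

The fallback sets out from 6. It removes the benzyl group before the formyl group exists and lets the phenoxide protect itself.
- H2 over Pd/C gives dimethyl (2R)-2-(3-hydroxy-4-methoxybenzyl)butanedioate F9.
- LiN(i-Pr)2 (2.2 equiv, the first equivalent forming the lithium phenoxide) followed by 7 and a cold acidic quench comes back to the route at 10.

## Further compounds

F1 | step 7 | (4R)-4-[3-(benzyloxy)-4-methoxybenzyl]oxolan-2-one | COc1ccc(C[C@H]2COC(=O)C2)cc1OCc1ccccc1
F2 | step 7 | (3S,4R)-3-{[4-(benzyloxy)-3-methoxyphenyl](hydroxy)methyl}-4-[3-(benzyloxy)-4-methoxybenzyl]oxolan-2-one (carbinol epimers) | COc1ccc(C[C@H]2COC(=O)[C@@H]2C(O)c2ccc(OCc3ccccc3)c(OC)c2)cc1OCc1ccccc1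
F3 | step 7 | all-trans (1S,2R,3R, tetralin numbering) 6-benzyloxy-1-(4-benzyloxy-3-methoxyphenyl)-7-methoxytetralin 2,3-γ-lactone (C2 carbonyl, C3 CH2O) | COc1cc([C@H]2c3cc(OC)c(OCc4ccccc4)cc3C[C@H]3COC(=O)[C@H]23)ccc1OCc1ccccc1
F4 | step 7 | 6,4′-di-O-benzyl-(1S,2R,3R)-isolariciresinol | COc1cc([C@H]2c3cc(OC)c(OCc4ccccc4)cc3C[C@@H](CO)[C@@H]2CO)ccc1OCc1ccccc1
F5 | step 5 | (2R)-2-[3-(benzyloxy)-4-methoxybenzyl]butanedioic acid | COc1ccc(C[C@@H](C(=O)O)CC(=O)O)cc1OCc1ccccc1
F6 | step 5 | (3R)-3-[3-(benzyloxy)-4-methoxybenzyl]oxolane-2,5-dione | COc1ccc(C[C@@H]2CC(=O)OC2=O)cc1OCc1ccccc1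
F7 | step 5 | (2R)-2-[3-(benzyloxy)-4-methoxybenzyl]-4-methoxy-4-oxobutanoic acid | COc1ccc(C[C@@H](C(=O)O)CC(=O)OC)cc1OCc1ccccc1
F8 | step 5 | (2R)-2-[3-(benzyloxy)-4-methoxybenzyl]-3-formyl-4-methoxy-4-oxobutanoic acid (C3 labile) | COc1ccc(C[C@@H](C(=O)O)C(C=O)C(=O)OC)cc1OCc1ccccc1
F9 | step 6 | dimethyl (2R)-2-(3-hydroxy-4-methoxybenzyl)butanedioate | COc1ccc(C[C@@H](C(=O)OC)CC(=O)OC)cc1O
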